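**Retrosynthetic overview**
- **C6–C(=O) disconnection.** Retro-hydroacylation of the acylhydroquinone gives (S)-2H-chromene-5,8-dione and (E)-4-acetoxycinnamaldehyde. In the forward sense, a light-driven quinone–aldehyde coupling joins the halves and reduces the quinone to the C5/C8 diol in the same event.
- **Enabling feature.** In the benzo ring (C4a–C5–C6–C7–C8–C8a) the C5–OH and C8–OH are para, so the ring is a masked p-quinone whose only free C=C is C6=C7. Pyran O1 on C8a is a vinylogous-ester donor to C5=O (O1–C8a=C4a–C5=O), which leaves C8=O/C7=C6 as the acceptor and C6 as its β-carbon.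
- **Quinone.** It comes from the 5,8-dimethoxy-2H-chromene by oxidative demethylation. That chromene comes from RCM of an o-vinylaryl tertiary allyl ether (C3=C4).
- **C2, the only stereocentre.** It is the carbinol carbon of (S)-linalool, O-arylated by SNAr with its C–O bond intact. The side-chain C=C becomes the tertiary alcohol by epoxidation and hydride opening before RCM.
- **Ring order.** Both benzene rings are bought, the pyran ring is closed in step 6, and no ring is formed afterwards.

Key step: step 9

Assumption: (S)-(+)-linalool (coriandrol) is taken as a purchasable chiral-pool alcohol of high enantiomeric purity. Its carbinol C–O bond is never broken, so the enantiomeric purity of the target is that of this lot.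

Step 1
Reactants: 1 2-fluoro-1,4-dimethoxybenzene
Product: 3 2-fluoro-3,6-dimethoxybenzaldehyde, via aryllithium 2 (not isolated)
Conditions: n-BuLi, THF, −78 °C; DMF, −78 → 0 °C; H2O
Reagents that add atoms: N,N-dimethylformamide, CN(C)C=O
Why: Directed ortho-metalation followed by formylation, in which the C–H flanked by F and OMe is the most acidic ring position so that CHO should enter between the two directing groups, while −78 °C suppresses LiF loss to the aryne.

Step 2
Reactants: 3 2-fluoro-3,6-dimethoxybenzaldehyde, 4 (S)-(+)-linalool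
Product: 6 2-{[(3S)-3,7-dimethylocta-1,6-dien-3-yl]oxy}-3,6-dimethoxybenzaldehyde, via potassium alkoxide 5 (not isolated)
Conditions: 4, KHMDS, THF, 0 °C; then 3, 0 → 45 °C
Reagents that add atoms: none
Why: SNAr (addition–elimination) of a potassium tert-alkoxide on an ortho-formyl-activated aryl fluoride is a known entry to hindered alkyl aryl ethers, and because the carbinol C–O bond is untouched the (S) configuration of 4 is carried over unchanged as the future C2.

Step 3
Reactants: 6 2-{[(3S)-3,7-dimethylocta-1,6-dien-3-yl]oxy}-3,6-dimethoxybenzaldehyde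
Product: 7 2-{[(3S)-5-(3,3-dimethyloxiran-2-yl)-3-methylpent-1-en-3-yl]oxy}-3,6-dimethoxybenzaldehyde (both epimers at the oxirane CH)
Conditions: mCPBA (1.0 equiv), CH2Cl2, −10 → 0 °C
Reagents that add atoms: 3-chloroperoxybenzoic acid, OOC(=O)c1cccc(Cl)c1
Why: Prilezhaev epoxidation follows alkene nucleophilicity, so the trisubstituted alkene should react much faster than the aryloxy-deactivated vinyl group or the hindered aldehyde (Dakin-type oxidation), and the new oxirane CH is an inconsequential epimer mixture because it becomes CH2 in step 5.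

Step 4
Reactants: 7 epoxy aldehyde
Product: 8 2-[(3S)-3-(2-ethenyl-3,6-dimethoxyphenoxy)-3-methylpent-4-en-1-yl]-3,3-dimethyloxirane (both epimers at the oxirane CH)
Conditions: MePPh3Br, KOt-Bu, THF, 0 °C; then 7, 0 °C → rt
Reagents that add atoms: methyltriphenylphosphonium bromide, C[P+](c1ccccc1)(c1ccccc1)c1ccccc1.[Br-]
Why: Wittig methylenation of a non-enolisable aromatic aldehyde, to which the trisubstituted epoxide and the allyl aryl ether are inert.

Step 5
Reactants: 8 epoxy styrene
Product: 9 (6S)-6-(2-ethenyl-3,6-dimethoxyphenoxy)-2,6-dimethyloct-7-en-2-ol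
Conditions: LiAlH4, THF, 0 → 40 °C; aqueous work-up
Reagents that add atoms: none
Why: SN2-type hydride opening of a trisubstituted epoxide at its less substituted carbon should give the tertiary alcohol and erase the epimeric centre, while styrene, vinyl group and aryl ethers do not react with LiAlH4.

Step 6
Reactants: 9 (6S)-6-(2-ethenyl-3,6-dimethoxyphenoxy)-2,6-dimethyloct-7-en-2-ol
Product: 10 5-[(2S)-5,8-dimethoxy-2-methyl-2H-chromen-2-yl]-2-methylpentan-2-ol
Conditions: (H2IMes)(PCy3)Cl2Ru=CHPh (cat.), CH2Cl2 (dilute), 40 °C
Reagents that add atoms: none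
Why: Ring-closing metathesis of an o-vinylaryl allyl ether (six-membered ring, loss of ethene) is an established 2H-chromene synthesis that is helped by the geminal substitution at C2, tolerates the free tertiary alcohol, leaves C2 untouched, has no competing side-chain alkene after step 5, and runs far below the temperature of an aryl allyl ether Claisen rearrangement.

Step 7
Reactants: 10 5-[(2S)-5,8-dimethoxy-2-methyl-2H-chromen-2-yl]-2-methylpentan-2-ol
Product: 11 (2S)-2-(4-hydroxy-4-methylpentyl)-2-methyl-2H-chromene-5,8-dione
Conditions: (NH4)2Ce(NO3)6 (2.2 equiv), MeCN/H2O, 0 °C, short contact; product kept cold and dark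
Reagents that add atoms: water, O
Why: Ce(IV) oxidative demethylation of a 1,4-dimethoxyarene (two-electron oxidation, water attacks the two ipso carbons, methanol leaves) is the standard route to p-quinones and spares O1, which has no para alkoxy partner, as well as C2.

Step 8
Reactants: 12 4-acetoxybenzaldehyde
Product: 13 (E)-4-acetoxycinnamaldehyde
Conditions: Ph3P=CHCHO (1.0 equiv), toluene, 80 °C
Reagents that add atoms: (triphenylphosphoranylidene)acetaldehyde, O=CC=P(c1ccccc1)(c1ccccc1)c1ccccc1
Why: Wittig olefination with a stabilised formyl ylide is E-selective, neutral enough for the aryl acetate, and limited to one homologation by the stoichiometry.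

Step 9
Reactants: 11 (2S)-2-(4-hydroxy-4-methylpentyl)-2-methyl-2H-chromene-5,8-dione, 13 (E)-4-acetoxycinnamaldehyde
Product: 15 4-{(E)-3-[(2S)-5,8-dihydroxy-2-(4-hydroxy-4-methylpentyl)-2-methyl-2H-chromen-6-yl]-3-oxoprop-1-enyl}phenyl acetate, via dienone tautomer 14 (not isolated)
Conditions: 13 (3 equiv), hν (blue LED, 450 nm), degassed PhCF3, 5 °C, thin-film/flow reactor, work-up in the dark
Reagents that add atoms: none
Why: Visible light populates the n,π* triplet of quinone 11, which abstracts the formyl H of 13; the nucleophilic, non-decarbonylating σ-enoyl radical adds to C6 of ground-state 11, the adduct radical takes H back from the semiquinone (regenerating 11) to give dienone 14, and enolisation of its C6–H aromatises the ring, so one redox-neutral, fully atom-economic event makes the C6–C(=O) bond, unveils both the C5 and C8 phenols and installs the chelated 2'-hydroxychalcone with no protecting group on this ring or on the tertiary alcohol. The closest known reaction type is the photo-Friedel–Crafts acylation of 1,4-benzo- and 1,4-naphthoquinones with aliphatic, aromatic and α,β-unsaturated aldehydes, which gives acylhydroquinones directly. No ring is closed and no lasting stereocentre is created (C6 of 14 is transient), and C2 is a spectator whose integrity only requires that the pyran ring stays closed, hence long-wavelength light, low temperature and short residence time. The step needs C6 over C7 selectivity, which the substrate secures because O1 on C8a feeds electron density through C8a=C4a into C5=O, so that the C8=O/C7=C6 enone is the better acceptor and C6, its β-carbon and the site para to O1, is attacked as in the 2,5-selective additions to 2-alkoxy-1,4-benzoquinones. It also needs formyl C–H abstraction to win over O–H abstraction and alkene photochemistry, which is served by masking the B-ring phenol as an electron-poor acetate, by the absence of any H on C2 next to O1 (no intramolecular abstraction–cyclisation of the alkoxyquinone), by the transparency of 13 at 450 nm and by the acceptor character of the enal C=C, a poor partner for [2+2] or oxetane formation. The E geometry is the thermodynamic one of both the enoyl radical (ketenyl–allyl resonance) and the chelated chalcone, so any Z material should drain to E.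

Step 10
Reactants: 15 4-O-acetyl derivative of the target
Product: 16 (E)-1-[(2S)-5,8-dihydroxy-2-(4-hydroxy-4-methylpentyl)-2-methyl-2H-chromen-6-yl]-3-(4-hydroxyphenyl)prop-2-en-1-one
Conditions: K2CO3 (cat.), degassed MeOH, 0 °C, Ar; AcOH quench
Reagents that add atoms: none
Why: Base-catalysed transesterification cleaves an aryl acetate within minutes at 0 °C, conditions under which oxa-Michael closure of the chelated 2'-hydroxychalcone to the flavanone is slow and, with oxygen excluded, the acyl-deactivated hydroquinone is not oxidised.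

**Compound list**
1 | 2-fluoro-1,4-dimethoxybenzene | COc1ccc(OC)cc1F | starting material
2 | (2-fluoro-3,6-dimethoxyphenyl)lithium | [Li]c1c(F)c(OC)ccc1OC | intermediate
3 | 2-fluoro-3,6-dimethoxybenzaldehyde | O=Cc1c(F)c(OC)ccc1OC | intermediate
4 | (S)-(+)-linalool, (3S)-3,7-dimethylocta-1,6-dien-3-ol | CC(C)=CCC[C@@](O)(C)C=C | starting material
5 | potassium (3S)-3,7-dimethylocta-1,6-dien-3-olate | CC(C)=CCC[C@@]([O-])(C)C=C.[K+] | intermediate
6 | 2-{[(3S)-3,7-dimethylocta-1,6-dien-3-yl]oxy}-3,6-dimethoxybenzaldehyde | CC(C)=CCC[C@@](Oc1c(OC)ccc(OC)c1C=O)(C)C=C | intermediate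
7 | 2-{[(3S)-5-(3,3-dimethyloxiran-2-yl)-3-methylpent-1-en-3-yl]oxy}-3,6-dimethoxybenzaldehyde (oxirane CH: both epimers) | CC1(C)OC1CC[C@@](Oc2c(OC)ccc(OC)c2C=O)(C)C=C | intermediate
8 | 2-[(3S)-3-(2-ethenyl-3,6-dimethoxyphenoxy)-3-methylpent-4-en-1-yl]-3,3-dimethyloxirane (oxirane CH: both epimers) | CC1(C)OC1CC[C@@](Oc2c(OC)ccc(OC)c2C=C)(C)C=C | intermediate
9 | (6S)-6-(2-ethenyl-3,6-dimethoxyphenoxy)-2,6-dimethyloct-7-en-2-ol | CC(C)(O)CCC[C@@](Oc1c(OC)ccc(OC)c1C=C)(C)C=C | intermediate
10 | 5-[(2S)-5,8-dimethoxy-2-methyl-2H-chromen-2-yl]-2-methylpentan-2-ol | CC(C)(O)CCC[C@@]1(C)C=Cc2c(OC)ccc(OC)c2O1 | intermediate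
11 | (2S)-2-(4-hydroxy-4-methylpentyl)-2-methyl-2H-chromene-5,8-dione | CC(C)(O)CCC[C@@]1(C)C=CC2=C(O1)C(=O)C=CC2=O | intermediate
12 | 4-acetoxybenzaldehyde | CC(=O)Oc1ccc(C=O)cc1 | starting material
13 | (E)-4-acetoxycinnamaldehyde | CC(=O)Oc1ccc(/C=C/C=O)cc1 | intermediate
14 | 4-{(E)-3-[(2S)-8-hydroxy-2-(4-hydroxy-4-methylpentyl)-2-methyl-5-oxo-5,6-dihydro-2H-chromen-6-yl]-3-oxoprop-1-enyl}phenyl acetate (C6: both epimers) | CC(C)(O)CCC[C@@]1(C)C=CC2=C(O1)C(O)=CC(C(=O)/C=C/c3ccc(OC(C)=O)cc3)C2=O | intermediate
15 | 4-{(E)-3-[(2S)-5,8-dihydroxy-2-(4-hydroxy-4-methylpentyl)-2-methyl-2H-chromen-6-yl]-3-oxoprop-1-enyl}phenyl acetate | CC(C)(O)CCC[C@@]1(C)C=Cc2c(O)c(C(=O)/C=C/c3ccc(OC(C)=O)cc3)cc(O)c2O1 | intermediate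
16 | (E)-1-[(2S)-5,8-dihydroxy-2-(4-hydroxy-4-methylpentyl)-2-methyl-2H-chromen-6-yl]-3-(4-hydroxyphenyl)prop-2-en-1-one | CC(C)(O)CCC[C@@]1(C)C=Cc2c(O)c(C(=O)/C=C/c3ccc(O)cc3)cc(O)c2O1 | target

Total step count: 10. Longest linear sequence: 9 (steps 1–7, 9, 10).

**Steps most likely to fail**

**1. Step 9.** Three processes may go wrong:
- light-induced electrocyclic opening and reclosure of the pyran ring of 11 or 15, which would erode the C2 configuration;
- insufficient discrimination between C6 and C7 by the acyl radical;
- unproductive energy transfer from the quinone triplet to the enal, giving E/Z scrambling and a stalled conversion.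

The fallback makes the same bond by polar chemistry in the dark. It sets out from 10 and comes back at 15. Electrophilic iodination of 10 (NIS, MeCN, −20 °C) should go to the position para to O1 and ortho to the C5 methoxy group, giving 5-[(2S)-6-iodo-5,8-dimethoxy-2-methyl-2H-chromen-2-yl]-2-methylpentan-2-ol F1. I/Mg exchange (i-PrMgCl·LiCl, 2.2 equiv, THF, 0 °C) gives the C6-arylmagnesium chloride with magnesiated side-chain alkoxide F2. At −78 °C this adds 1,2 to the aldehyde of 13 faster than it attacks the acetate, giving the allylic benzylic carbinol F3 (epimer mixture). MnO2 (CH2Cl2, rt) oxidises it to the 5,8-dimethoxychalcone acetate F4. Ce(IV) oxidative demethylation (MeCN/H2O, 0 °C) gives the 6-acyl-5,8-quinone F5, which is reduced in the same flask with aqueous Na2S2O4 to 15.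

**2. Step 2.** The addition–elimination may be sluggish at a fluoride flanked by CHO and OMe on a donor-rich ring. The alkoxide may also attack the formyl group and cause hydride-transfer disproportionation of the aldehyde.

The fallback reverses the polarity of the C–O bond formation. It sets out from 3 and comes back at 6. Displacement of fluoride by hydroxide (KOH, DMSO/H2O, 60 °C, then acid) gives 2-hydroxy-3,6-dimethoxybenzaldehyde F6. F6 is then O-alkylated with geranyl methyl carbonate F7 (made from geraniol and methyl chloroformate, pyridine) under Pd(0)-catalysed asymmetric allylic alkylation conditions [Pd2(dba)3, C2-symmetric trans-1,2-diaminocyclohexane bis(2-diphenylphosphinobenzamide) ligand, CH2Cl2, rt]. The phenoxide attacks the more substituted π-allyl terminus, as in the known Pd-catalysed formation of 1,1-dialkylallyl aryl ethers. The stereocentre then comes from the ligand, whose antipode is fixed by correlation with 6 derived from 4.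

**3. Step 7.** Water or nitrate may add to the radical cation at the electron-rich C3=C4 bond. The acidic Ce(IV) medium may also ionise the pyran C2–O1 bond.

The fallback replaces the chemical oxidant and acid by electrolysis in base. It sets out from 10 and comes back at 11. Anodic oxidation (Pt anode, undivided cell, KOH/MeOH, 0 °C) gives the quinone bis(dimethyl ketal) F8. Mild hydrolysis (aqueous AcOH/acetone, 0 °C) then converts it into 11.

**Further compounds**
F1 | step 9 | 5-[(2S)-6-iodo-5,8-dimethoxy-2-methyl-2H-chromen-2-yl]-2-methylpentan-2-ol | CC(C)(O)CCC[C@@]1(C)C=Cc2c(OC)c(I)cc(OC)c2O1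
F2 | step 9 | C6-arylmagnesium chloride with magnesiated side-chain alkoxide | CC(C)(O[Mg]Cl)CCC[C@@]1(C)C=Cc2c(OC)c([Mg]Cl)cc(OC)c2O1
F3 | step 9 | 4-{(E)-3-hydroxy-3-[(2S)-2-(4-hydroxy-4-methylpentyl)-5,8-dimethoxy-2-methyl-2H-chromen-6-yl]prop-1-enyl}phenyl acetate (carbinol epimers) | CC(C)(O)CCC[C@@]1(C)C=Cc2c(OC)c(C(O)/C=C/c3ccc(OC(C)=O)cc3)cc(OC)c2O1
F4 | step 9 | 4-{(E)-3-[(2S)-2-(4-hydroxy-4-methylpentyl)-5,8-dimethoxy-2-methyl-2H-chromen-6-yl]-3-oxoprop-1-enyl}phenyl acetate | CC(C)(O)CCC[C@@]1(C)C=Cc2c(OC)c(C(=O)/C=C/c3ccc(OC(C)=O)cc3)cc(OC)c2O1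
F5 | step 9 | 4-{(E)-3-[(2S)-2-(4-hydroxy-4-methylpentyl)-2-methyl-5,8-dioxo-5,8-dihydro-2H-chromen-6-yl]-3-oxoprop-1-enyl}phenyl acetate | CC(C)(O)CCC[C@@]1(C)C=CC2=C(O1)C(=O)C=C(C(=O)/C=C/c3ccc(OC(C)=O)cc3)C2=O
F6 | step 2 | 2-hydroxy-3,6-dimethoxybenzaldehyde | O=Cc1c(O)c(OC)ccc1OC
F7 | step 2 | geranyl methyl carbonate | CC(C)=CCC/C(C)=C/COC(=O)OC
F8 | step 7 | 5-[(2S)-5,5,8,8-tetramethoxy-2-methyl-5,8-dihydro-2H-chromen-2-yl]-2-methylpentan-2-ol | CC(C)(O)CCC[C@@]1(C)C=CC2=C(O1)C(OC)(OC)C=CC2(OC)OC
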